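**Plan**
- The quinone ring is labelled Q1 (C–OMe), Q2 (C–indol-3-yl), Q3 (C=O), Q4 (C–OMe), Q5 (C–7-prenylindol-3-yl), Q6 (C=O). Its halves Q2–Q1–Q6 and Q5–Q4–Q3 are each the aryl-carbon/oxygenated-carbon/carboxyl-carbon chain of an indol-3-ylpyruvate, lying head to tail; this is what allows a double Dieckmann closure.
- Retrosynthesis: cut the two O–CH3 bonds, then the ring bonds Q2–Q3 and Q5–Q6. The two pyruvates are held together by an enol ester Q4–O–C(=O)Q6, with unit A masked as a TBS enol ether and unit B carried as its methyl ester.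
- Forward: unit B comes from 7-bromoindole (C7 prenylation, C3 formylation, azlactone, hydrolysis, methyl ester); unit A comes from indole-3-pyruvic acid by silylation; DCC esterification joins them.
- Fluoride, then methoxide, forms Q2–Q3 (transient pyrandione lactone) and then Q5–Q6, which closes the only new ring, the six-membered carbocycle; O-methylation ends the route.
- Stereochemistry: the target has no stereocentre and no stereogenic alkene. The Z enol geometries of the intermediates are the thermodynamic ones and vanish in the quinone.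

Key step: step 8

Assumption: pyruvic acids 7 and 9 are drawn as keto acids and ester 8 as its Z-enol (the reacting tautomer); the indole nitrogen is taken to be acetylated during azlactone formation, and any N–H azlactone would converge in step 4. Prenyl means 3-methylbut-2-en-1-yl.

**Step 1**
Reactants: 1 7-bromo-1H-indole; 2 prenyl bromide
Product: 3 7-prenyl-1H-indole
Conditions: KH, THF, 0 °C; t-BuLi (2.1 equiv), −78 °C; 2 (1.05 equiv), −78 to −40 °C; H2O
Reagents that add atoms: none
Why: Deprotonation of N–H followed by bromine–lithium exchange gives the C7 aryllithium, which should alkylate at the primary carbon of prenyl bromide (SN2) well before the potassium indolide nitrogen reacts at low temperature.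

**Step 2**
Reactants: 3 7-prenyl-1H-indole
Product: 4 7-prenyl-1H-indole-3-carbaldehyde
Conditions: POCl3, DMF, 0 °C to rt; then 2 M NaOH, 80 °C
Reagents that add atoms: N,N-dimethylformamide CN(C)C=O; water O
Why: Vilsmeier–Haack formylation, in which the chloroiminium ion attacks the most nucleophilic position (indole C3) and the iminium is hydrolysed by base, while the much less nucleophilic prenyl alkene should be left alone.

**Step 3**
Reactants: 4 7-prenyl-1H-indole-3-carbaldehyde; 5 N-acetylglycine
Product: 6 (4Z)-4-[(1-acetyl-7-prenylindol-3-yl)methylidene]-2-methyl-1,3-oxazol-5(4H)-one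
Conditions: Ac2O, NaOAc, 100 °C
Reagents that add atoms: acetic anhydride CC(=O)OC(C)=O
Why: Erlenmeyer–Plöchl azlactone synthesis, in which N-acetylglycine cyclises to 2-methyloxazol-5-one and its C4 condenses with the aldehyde (activated by concurrent N-acetylation of the indole) to give the thermodynamically preferred Z-alkylidene azlactone.

**Step 4**
Reactants: 6 (4Z)-4-[(1-acetyl-7-prenylindol-3-yl)methylidene]-2-methyl-1,3-oxazol-5(4H)-one
Product: 7 3-(7-prenyl-1H-indol-3-yl)-2-oxopropanoic acid
Conditions: 2 M NaOH (degassed), reflux, N2; then cold 2 M HCl to pH 2–3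
Reagents that add atoms: water O
Why: Alkaline azlactone hydrolysis (the classical arylpyruvic acid synthesis), in which hydroxide opens the lactone, cleaves both acetamides and hydrolyses the resulting enamine to the keto acid; the prenyl alkene is inert to base and air is excluded because indolylpyruvates autoxidise.

**Step 5**
Reactants: 7 3-(7-prenyl-1H-indol-3-yl)-2-oxopropanoic acid
Product: 8 methyl (Z)-2-hydroxy-3-(7-prenyl-1H-indol-3-yl)prop-2-enoate
Conditions: DBU (1.0 equiv), MeI (1.2 equiv), DMF, 0 °C, Ar
Reagents that add atoms: iodomethane CI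
Why: Carboxylate O-alkylation (SN2 on MeI); one equivalent of DBU ionises only the carboxylic acid, so the enol hydroxyl and the indole N–H should stay unalkylated and the ester settles as the conjugated Z-enol.

**Step 6**
Reactants: 9 indole-3-pyruvic acid
Product: 11 (Z)-2-(tert-butyldimethylsilyloxy)-3-(1H-indol-3-yl)prop-2-enoic acid, via bis-silylated pyruvate 10 (not isolated)
Conditions: TBSCl (2.3 equiv), imidazole, DMF, rt; then K2CO3 (1.1 equiv), MeOH/THF/H2O, 0 °C; aq. citric acid to pH 4–5
Reagents that add atoms: tert-butyldimethylsilyl chloride CC(C)(C)[Si](C)(C)Cl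
Why: Silylation of the enol and the acid with TBSCl/imidazole followed by selective hydrolysis of the far more labile silyl ester with carbonate, a standard way to a silyl-protected hydroxy acid; the push-pull enol silyl ether is expected to survive the brief mild base and the Z geometry of the stable enol is kept.

**Step 7**
Reactants: 8 methyl (Z)-2-hydroxy-3-(7-prenyl-1H-indol-3-yl)prop-2-enoate; 11 (Z)-2-(tert-butyldimethylsilyloxy)-3-(1H-indol-3-yl)prop-2-enoic acid
Product: 12 methyl (Z)-2-{[(Z)-2-(tert-butyldimethylsilyloxy)-3-(1H-indol-3-yl)prop-2-enoyl]oxy}-3-(7-prenyl-1H-indol-3-yl)prop-2-enoate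
Conditions: DCC, DMAP (cat.), CH2Cl2, 0 °C to rt
Reagents that add atoms: none
Why: Steglich esterification, in which the acylpyridinium derived from 11 is attacked by the acidic, phenol-like enol oxygen of 8 to give the enol ester; the indole N–H groups are too weakly nucleophilic to compete and the neutral conditions spare the silyl enol ether.

**Step 8**
Reactants: 12 methyl (Z)-2-{[(Z)-2-(tert-butyldimethylsilyloxy)-3-(1H-indol-3-yl)prop-2-enoyl]oxy}-3-(7-prenyl-1H-indol-3-yl)prop-2-enoate
Product: 15 2,5-dihydroxy-3-(1H-indol-3-yl)-6-(7-prenyl-1H-indol-3-yl)-1,4-benzoquinone, via pyrandione lactone 13 (not isolated), via open-chain trioxo ester 14 (not isolated)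
Conditions: CsF (3 equiv), DMF (0.02 M), 0 °C to rt, Ar; then NaOMe (3 equiv), MeOH, rt to 50 °C; cold 1 M HCl
Reagents that add atoms: none
Why: Proposed new method: fluoride removes the enol silyl group of unit A and the cesium enolate attacks through Q2 the methyl ester carbon Q3 of unit B, a 6-(enolendo)-exo-trig Dieckmann acylation that gives the 6-alkylidene-pyran-2,5-dione 13 and methoxide. Because acidic 13 quenches its own methoxide, NaOMe is then added; it opens the enol lactone at Q6 to the methyl ester enolate 14, whose carbon Q5 attacks Q6 in a second 6-(enolendo)-exo-trig Dieckmann acylation, and the resulting cyclohexanetetraone tautomerises to the dihydroxyquinone, whose stable dianion drives the sequence. The closest known reactions are the base-mediated Dieckmann closure of O-acylated arylpyruvate enol esters to 6-arylidene-3-hydroxypyran-2,5-diones and the alkoxide-induced acyl shift of such pyrandiones to 2,5-dihydroxy-3,6-diaryl-1,4-benzoquinones; the new element is the one-flask fluoride trigger on an unsymmetrical bis-indolyl substrate. The only ring kept is the six-membered carbocycle, the lactone ring being transient, and no stereocentre is formed. The selectivity needed is hetero- over homo-dimerisation, and the enol ester tether should secure it because the first C–C bond forms inside the linked pair under fluoride alone, before any methoxide that could cut the tether is added. O-acylation of the enolate at Q3 would only give a dilactone that methoxide reopens to either tether isomer, and both isomers lead to the same quinone.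

**Step 9**
Reactants: 15 2,5-dihydroxy-3-(1H-indol-3-yl)-6-(7-prenyl-1H-indol-3-yl)-1,4-benzoquinone
Product: 16 2,5-dimethoxy-3-(1H-indol-3-yl)-6-(7-prenyl-1H-indol-3-yl)-1,4-benzoquinone
Conditions: TMSCHN2 (excess), MeOH/CH2Cl2, 0 °C to rt
Reagents that add atoms: trimethylsilyldiazomethane C[Si](C)(C)C=[N+]=[N-]
Why: O-methylation of the two vinylogous carboxylic acid hydroxyls by diazomethane generated from TMSCHN2 and methanol, a reaction type known to convert 2,5-dihydroxy-3,6-diarylbenzoquinones into their 2,5-dimethyl ethers without touching the far less acidic indole N–H.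

**Compound list**
1 | 7-bromo-1H-indole | Brc1cccc2cc[nH]c12 | starting material
2 | prenyl bromide (1-bromo-3-methylbut-2-ene) | CC(C)=CCBr | starting material
3 | 7-prenyl-1H-indole | CC(C)=CCc1cccc2cc[nH]c12 | intermediate
4 | 7-prenyl-1H-indole-3-carbaldehyde | O=Cc1c[nH]c2c(CC=C(C)C)cccc12 | intermediate
5 | N-acetylglycine | CC(=O)NCC(=O)O | starting material
6 | (4Z)-4-[(1-acetyl-7-prenylindol-3-yl)methylidene]-2-methyl-1,3-oxazol-5(4H)-one | CC1=N/C(=C\c2cn(C(C)=O)c3c(CC=C(C)C)cccc23)C(=O)O1 | intermediate
7 | 3-(7-prenyl-1H-indol-3-yl)-2-oxopropanoic acid | O=C(O)C(=O)Cc1c[nH]c2c(CC=C(C)C)cccc12 | intermediate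
8 | methyl (Z)-2-hydroxy-3-(7-prenyl-1H-indol-3-yl)prop-2-enoate | COC(=O)/C(O)=C/c1c[nH]c2c(CC=C(C)C)cccc12 | intermediate
9 | indole-3-pyruvic acid | O=C(O)C(=O)Cc1c[nH]c2ccccc12 | starting material
10 | tert-butyldimethylsilyl (Z)-2-(tert-butyldimethylsilyloxy)-3-(1H-indol-3-yl)prop-2-enoate | CC(C)(C)[Si](C)(C)OC(=O)/C(O[Si](C)(C)C(C)(C)C)=C/c1c[nH]c2ccccc12 | intermediate (not isolated)
11 | (Z)-2-(tert-butyldimethylsilyloxy)-3-(1H-indol-3-yl)prop-2-enoic acid | OC(=O)/C(O[Si](C)(C)C(C)(C)C)=C/c1c[nH]c2ccccc12 | intermediate
12 | methyl (Z)-2-{[(Z)-2-(tert-butyldimethylsilyloxy)-3-(1H-indol-3-yl)prop-2-enoyl]oxy}-3-(7-prenyl-1H-indol-3-yl)prop-2-enoate | COC(=O)/C(OC(=O)/C(O[Si](C)(C)C(C)(C)C)=C/c1c[nH]c2ccccc12)=C/c1c[nH]c2c(CC=C(C)C)cccc12 | intermediate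
13 | (6Z)-3-hydroxy-4-(1H-indol-3-yl)-6-[(7-prenyl-1H-indol-3-yl)methylidene]-2H-pyran-2,5(6H)-dione | O=C1O/C(=C\c2c[nH]c3c(CC=C(C)C)cccc23)C(=O)C(c2c[nH]c3ccccc23)=C1O | intermediate (not isolated)
14 | methyl (2Z,5Z)-2,5-dihydroxy-3-(1H-indol-3-yl)-6-(7-prenyl-1H-indol-3-yl)-4-oxohexa-2,5-dienoate (formed as its anion, drawn as the neutral bis-enol) | COC(=O)/C(O)=C(\c1c[nH]c2ccccc12)C(=O)/C(O)=C/c1c[nH]c2c(CC=C(C)C)cccc12 | intermediate (not isolated)
15 | 2,5-dihydroxy-3-(1H-indol-3-yl)-6-(7-prenyl-1H-indol-3-yl)-1,4-benzoquinone | OC1=C(c2c[nH]c3ccccc23)C(=O)C(O)=C(c2c[nH]c3c(CC=C(C)C)cccc23)C1=O | intermediate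
16 | 2,5-dimethoxy-3-(1H-indol-3-yl)-6-(7-prenyl-1H-indol-3-yl)-1,4-benzoquinone | COC1=C(c2c[nH]c3ccccc23)C(=O)C(OC)=C(c2c[nH]c3c(CC=C(C)C)cccc23)C1=O | target

**Step count**
Total: 9 steps. Longest linear sequence: 8 steps (1, 2, 3, 4, 5, 7, 8, 9); step 6 is the one-step side branch.

**Steps most likely to fail**

Step 8. The ester carbon Q3 is deactivated by push-pull conjugation with indole B, and the tether ester must rotate into its s-cis conformer before Q2 can reach it. The first C–C bond may therefore form slowly, and intermolecular acyl transfer or methanolysis of the tether could separate the two halves before they are joined, which would erase the cross-selectivity; the free enolates may also be protonated or air-oxidised. The fallback uses known chemistry, sets out from 3 and returns at 15. Commercial indole is added under acid promotion (conc. HCl, THF) to 2,5-dichloro-1,4-benzoquinone to give 2,5-dichloro-3-(1H-indol-3-yl)benzene-1,4-diol F1, which DDQ oxidises to 2,5-dichloro-3-(1H-indol-3-yl)-1,4-benzoquinone F2. Indole 3 is then added at the only free ring position (AcOH, to spare the prenyl group) to give 2,5-dichloro-3-(1H-indol-3-yl)-6-(7-prenyl-1H-indol-3-yl)benzene-1,4-diol F3, oxidised with DDQ to 2,5-dichloro-3-(1H-indol-3-yl)-6-(7-prenyl-1H-indol-3-yl)-1,4-benzoquinone F4. NaOH in aqueous MeOH at reflux replaces both chlorides by addition–elimination and gives 15 after acidification.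

Step 7. O-acylation of a weakly nucleophilic, hindered enol by a conjugated, deactivated acyl donor may be slow, so that the activated acid rearranges to the N-acylurea or the silyl enol ether is lost to adventitious acid. The fallback sets out from 11 and returns at 12. Acid 11 is converted under neutral conditions with 1-chloro-N,N,2-trimethylprop-1-en-1-amine in CH2Cl2 at 0 °C into (Z)-2-(tert-butyldimethylsilyloxy)-3-(1H-indol-3-yl)prop-2-enoyl chloride F5. This discrete acid chloride is added at −20 °C to enol 8 with Et3N and DMAP (cat.) to give 12.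

Step 6. The enol silyl group may be lost together with the silyl ester during hydrolysis or acidification, or the free acid may protodesilylate itself on concentration. The fallback sets out from 9 and returns at 11. The carboxylate of 9 is alkylated with allyl bromide and DBU in DMF to give allyl (Z)-2-hydroxy-3-(1H-indol-3-yl)prop-2-enoate F6. The enol is silylated with TBSCl and imidazole in DMF to give allyl (Z)-2-(tert-butyldimethylsilyloxy)-3-(1H-indol-3-yl)prop-2-enoate F7. The allyl ester is then removed under neutral conditions with Pd(PPh3)4 (cat.) and morpholine in THF to give 11 without exposing the silyl enol ether to base or aqueous acid.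

**Further compounds**
F1 | step 8 | 2,5-dichloro-3-(1H-indol-3-yl)benzene-1,4-diol | Oc1cc(Cl)c(O)c(-c2c[nH]c3ccccc23)c1Cl
F2 | step 8 | 2,5-dichloro-3-(1H-indol-3-yl)-1,4-benzoquinone | O=C1C=C(Cl)C(=O)C(c2c[nH]c3ccccc23)=C1Cl
F3 | step 8 | 2,5-dichloro-3-(1H-indol-3-yl)-6-(7-prenyl-1H-indol-3-yl)benzene-1,4-diol | Oc1c(-c2c[nH]c3c(CC=C(C)C)cccc23)c(Cl)c(O)c(-c2c[nH]c3ccccc23)c1Cl
F4 | step 8 | 2,5-dichloro-3-(1H-indol-3-yl)-6-(7-prenyl-1H-indol-3-yl)-1,4-benzoquinone | O=C1C(c2c[nH]c3c(CC=C(C)C)cccc23)=C(Cl)C(=O)C(c2c[nH]c3ccccc23)=C1Cl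
F5 | step 7 | (Z)-2-(tert-butyldimethylsilyloxy)-3-(1H-indol-3-yl)prop-2-enoyl chloride | ClC(=O)/C(O[Si](C)(C)C(C)(C)C)=C/c1c[nH]c2ccccc12
F6 | step 6 | allyl (Z)-2-hydroxy-3-(1H-indol-3-yl)prop-2-enoate | C=CCOC(=O)/C(O)=C/c1c[nH]c2ccccc12
F7 | step 6 | allyl (Z)-2-(tert-butyldimethylsilyloxy)-3-(1H-indol-3-yl)prop-2-enoate | C=CCOC(=O)/C(O[Si](C)(C)C(C)(C)C)=C/c1c[nH]c2ccccc12
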